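The pitfall with an impurity that destroys catalyst is to take its charge as the measure of the harm. The flask, followed so far as the ochre run, stands beside the earlier violet run. Their charges match, except that violet holds twice the impurity.

in all of them: substrate 0.20 M
- ochre: reagent 0.20 M; free catalyst 4 mM; impurity 1.8 mM; the very flask that is asked about, followed so far
- violet: reagent 0.20 M; free catalyst 4 mM; impurity 3.6 mM; run made earlier
- flask: reagent 0.200 M; free catalyst 4.0 mM; impurity 1.8 mM

ochre run (percent of the substrate charged)

| time / s | target / % | substrate / % |
|---|---|---|
| 10.0 | 0.2 | 98.8 |
| 20.0 | 0.3 | 98.2 |
| 40.0 | 2.4 | 96.9 |
| 80.0 | 4.3 | 94.7 |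

violet run (percent of the substrate charged)

| time / min | target / % | substrate / % |
|---|---|---|
| 1.33 | 0.2 | 99.1 |
| 3.00 | 1.6 | 97.7 |
| 4.00 | 2.3 | 97.7 |
| 6.00 | 4.3 | 96.4 |
| 8.00 | 6.2 | 94.6 |

(each reading ± 0.5 percentage points)

* apparent order in reagent when 10% of the substrate are converted (percent change of the rate of making target for one percent more reagent charged)
* factor on the rate of making target when 10% of the substrate are converted if free catalyst is charged twice over

- candidate steps: substrate + free catalyst <-> catalyst intermediate A; reagent + catalyst intermediate A <-> catalyst intermediate B; catalyst intermediate B -> catalyst intermediate C; catalyst intermediate C -> free catalyst + target; free catalyst + impurity -> spent catalyst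
- no earlier run changes the charge of free catalyst; that part of a forecast is a guess
- no earlier run changes the charge of reagent; that part of a forecast is a guess

Yet the slopes of target, read from 20.0 s to 80.0 s in ochre and from 3.00 min to 8.00 min in violet, differ by a factor of 4.35, more than the impurity ratio. I clear this up by asking what end state the poisoning step must reach. Impurity turns free catalyst into spent catalyst one for one, and it is charged below the catalyst in both runs, so in that step impurity is the limiting reagent. If the step runs to its end, the flask keeps 2.20 mM of catalyst that is not spent. I call this the working catalyst W, the catalyst charged minus the impurity charged. On the same reckoning violet keeps 0.400 mM, so W differs by a factor of 5.50. The slope reading, with its scatter, lies below this but above the impurity ratio.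

If rate follows W, charging the catalyst twice over gives 6.20 mM and a factor of 2.82. No run tests that, and none tests reagent, so I reckon no order.

The forecast gives an order of 0.35 and a factor of 2.8, and says “Whether the reagent step limits is untested”.

The flask gives an order of 0.63 and a factor of 2.83.

    substrate + free catalyst ⇌ catalyst intermediate A (K = 3.80 /M, k = 4.83 /M/s)
    reagent + catalyst intermediate A ⇌ catalyst intermediate B (K = 11.0 /M, k = 3.73 /M/s)
    catalyst intermediate B → catalyst intermediate C (k = 0.182 /s)
    catalyst intermediate C → free catalyst + target (k = 0.763 /s)
    free catalyst + impurity → spent catalyst (k = 2510 /M/s)

In the flask at 10.0 min, impurity stands at 0% of its charge and spent catalyst at 45.0% of the catalyst charged. W, at 2.20 mM, is 55.0% of that charge, and free catalyst with intermediates A, B and C together stands at 55.0%.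

(The numbers in the tables were generated by integration with constants of no real substance; scatter was added.)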